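A direct plan would take 2-geranyl-1,4-dimethoxybenzene A1 (aryl metal plus allylic halide), oxidise its terminal (E)-methyl group with SeO2 to the allylic alcohol A2, and convert this to the bromide A3.
Copper-catalysed coupling of A3 with β-cyclogeranylmagnesium chloride A4 would give the dimethyl ether A5. CAN would then give the quinone A6, and dithionite would reduce A6 to the target.
Weakest: the allyl–allyl coupling of A3 with A4. Both partners are ambident (α/γ, SN2/SN2′), the hindered allylic Grignard reagent would tend to homocouple, and the isomers would arise at the convergent step as oils that are hard to separate.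
Weak: the SeO2 oxidation of A1 to A2. It would have to pick one methyl group beside a doubly activated ArCH2–CH= position and a second alkene. It tends to stop short or over-oxidise, and the whole linear sequence passes through it.
Weak: the methyl ether/CAN/dithionite end game. Protection, oxidation and reduction would build no bond, and a strong one-electron oxidant would meet the electron-rich tetrasubstituted ring alkene in the most valuable intermediate.

## Retrosynthetic overview
Feature used (chain C1′ = benzylic CH2 to C9′ = CH2 on the cyclohexene): the phenol O on arene C1, arene C2, C1′ and the C2′=C3′ alkene are the opened form of a 4H-chromene (O1–C2=C3–C4–C4a–C8a). C3′ is therefore treated as a lactone carbonyl carbon that receives two carbon groups in turn.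
Key disconnection: C3′–CH3, by nickel-catalysed methylative opening of a 2-alkyl-4H-chromene. The ring forces O1 and C1′ to be cis, so exchange of O1 for CH3 with retention can give only the (E)-alkene, and it frees the phenol at the same time.
Second cut: C3′–C4′, by B-alkyl Suzuki–Miyaura coupling of the enol phosphate of a 6-silyloxychroman-2-one with a homoallylic borane. The borane comes from dihydro-β-ionone via the terminal alkyne, Zr-catalysed methylalumination/Pd vinylation (C7′–CH3, C5′–C6′, (E)-C6′=C7′) and 9-BBN.
Rings: the cyclohexene (dihydro-β-ionone) and the benzene ring (hydroquinone) are bought. One auxiliary pyranone ring is closed first (hydroquinone plus acrylic acid) and opened last.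
Design gain: every chain C–C bond is an sp2–sp3 or sp2–sp2 coupling without allylic ambiguity, and no allylic C–H oxidation is needed. The lactone oxygen protects itself, and the arene stays at the hydroquinone level throughout (one silyl ether, no quinone).

Key step: step 7

Assumption: the target has no stereocentre, so "single enantiomer" is taken to mean the single (2′E,6′E) geometric isomer.

## Route

Step 1
Reactants: 1 hydroquinone; 2 acrylic acid
Product: 3 6-hydroxychroman-2-one (6-hydroxy-3,4-dihydrocoumarin)
Conditions: Amberlyst-15, PhMe, reflux (Dean–Stark), 1 in excess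
Reagents that add atoms: none
Why: Acid-catalysed Friedel–Crafts conjugate addition (hydroarylation) of the electron-rich arene to acrylic acid followed by lactonisation should close the pyranone ring, since all four free positions of 1 are equivalent, the acylated oxygen deactivates 3 against a second annulation, and 1 itself inhibits radical polymerisation of 2.

Step 2
Reactants: 3 6-hydroxychroman-2-one
Product: 4 6-(triisopropylsilyloxy)chroman-2-one
Conditions: TIPSOTf, 2,6-lutidine, CH2Cl2, 0 °C
Reagents that add atoms: triisopropylsilyl trifluoromethanesulfonate, CC(C)[Si](OS(=O)(=O)C(F)(F)F)(C(C)C)C(C)C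
Why: Silylation of the only free phenol with a non-nucleophilic base leaves the aryl lactone closed, and the bulky aryl silyl ether should withstand the strong base, the aqueous coupling and the Grignard reagent of steps 3, 6 and 7.

Step 3
Reactants: 4 6-(triisopropylsilyloxy)chroman-2-one
Product: 5 6-(triisopropylsilyloxy)-4H-chromen-2-yl diphenyl phosphate
Conditions: (PhO)2P(O)Cl, KHMDS (added last), THF–DMPU, −78 °C
Reagents that add atoms: diphenyl chlorophosphate, O=P(Cl)(Oc1ccccc1)Oc1ccccc1
Why: Kinetic enolisation of the lactone at C3 in the presence of the chlorophosphate and O-phosphorylation (ketene acetal phosphate formation) turns the carbonyl carbon, the future C3′, into an alkenyl electrophile whose double bond can only lie in the ring, and the low temperature with internal quench should outrun loss of aryloxide from the enolate.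

Step 4
Reactants: 6 dihydro-β-ionone (4-(2,6,6-trimethylcyclohex-1-en-1-yl)butan-2-one)
Product: 8 2-(but-3-yn-1-yl)-1,3,3-trimethylcyclohex-1-ene, via enol diethyl phosphate 7 (not isolated)
Conditions: LDA, THF, −78 °C; ClP(O)(OEt)2, −78 °C to rt; LDA (2.3 equiv), −78 °C to rt; H2O
Reagents that add atoms: none
Why: Kinetic deprotonation at the methyl group, O-phosphorylation and base-induced elimination (conversion of a methyl ketone into a terminal alkyne via its enol phosphate) should turn the acetyl group into C7′≡C6′H and leave the hindered ring alkene untouched.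

Step 5
Reactants: 8 2-(but-3-yn-1-yl)-1,3,3-trimethylcyclohex-1-ene
Product: 10 2-[(3E)-3-methylhexa-3,5-dien-1-yl]-1,3,3-trimethylcyclohex-1-ene, via alkenyldimethylalane 9 (not isolated)
Conditions: Me3Al, Cp2ZrCl2 (cat.), CH2Cl2, 0 °C to rt; then CH2=CHBr, Pd(PPh3)4 (cat.), ZnCl2 (cat.), THF, rt
Reagents that add atoms: trimethylaluminium, C[Al](C)C; vinyl bromide, C=CBr
Why: Zr-catalysed syn-methylalumination (Negishi carboalumination) places CH3 on the internal carbon C7′ and aluminium on C6′ cis to it, and the Pd-catalysed alkenyl–alkenyl Negishi coupling replaces aluminium by vinyl with retention, so the (E)-C6′=C7′ alkene is fixed.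

Step 6
Reactants: 10 2-[(3E)-3-methylhexa-3,5-dien-1-yl]-1,3,3-trimethylcyclohex-1-ene; 5 6-(triisopropylsilyloxy)-4H-chromen-2-yl diphenyl phosphate
Product: 12 2-[(3E)-4-methyl-6-(2,6,6-trimethylcyclohex-1-en-1-yl)hex-3-en-1-yl]-6-(triisopropylsilyloxy)-4H-chromene, via B-alkyl-9-BBN 11 (not isolated)
Conditions: 9-BBN, THF, 0 °C to rt; then 5, Pd(PPh3)4 (cat.), aq. NaHCO3, DMF, 50 °C; basic alumina
Reagents that add atoms: none
Why: 9-BBN should add only to the terminal monosubstituted end of the diene with boron on C4′, because the tri- and tetrasubstituted alkenes are too hindered, and the B-alkyl Suzuki–Miyaura coupling with the lactone-derived ketene acetal phosphate forms C3′–C4′ as an sp3–sp2 bond without allylic ambiguity.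

Step 7
Reactants: 12 2-[(3E)-4-methyl-6-(2,6,6-trimethylcyclohex-1-en-1-yl)hex-3-en-1-yl]-6-(triisopropylsilyloxy)-4H-chromene
Product: 13 2-[(2E,6E)-3,7-dimethyl-9-(2,6,6-trimethylcyclohex-1-en-1-yl)nona-2,6-dien-1-yl]-4-(triisopropylsilyloxy)phenol
Conditions: MeMgBr (4 equiv), NiCl2(PPh3)2 (10 mol %), PhMe, 70 °C, Ar; then H2O
Reagents that add atoms: methylmagnesium bromide, C[Mg]Br
Why: Ni(0), formed from NiCl2(PPh3)2 and MeMgBr, should insert into the alkenyl C2–O1 bond of the cyclic enol ether, take up methyl from magnesium and form the C3′–CH3 bond by reductive elimination with retention, so that the pyran ring opens to the magnesium phenoxide of 13. The closest known reaction type is the Wenkert-type nickel-catalysed Grignard coupling of enol ethers, which has been used on 5-alkyl-2,3-dihydrofurans, 6-alkyl-3,4-dihydro-2H-pyrans and benzofuran to make stereodefined alkenes by ring opening. The step closes no ring and creates no stereocentre; its stereochemical task is the C2′=C3′ geometry, which is controlled by the ring of 12, where O1 and C4 (= C1′) are necessarily cis, so that CH3 ends cis to C1′ and the C4′ chain trans to it, i.e. (E). The selectivity needed is alkenyl C–O over the aryl C8a–O1 and C6–OSi bonds, and it is secured by the triphenylphosphine catalyst, which does not activate simple aryl ethers, and by the aryloxide, a better leaving group than the alkoxides of the precedents. MeMgBr has no β-hydrogen, so no nickel hydride should arise that could reduce the C–O bond or move the enol ether, the skipped aryl/alkene unit or the remote alkenes. In one operation the last carbon is added, the second (E)-alkene is fixed and the ortho phenol is set free.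

Step 8
Reactants: 13 2-[(2E,6E)-3,7-dimethyl-9-(2,6,6-trimethylcyclohex-1-en-1-yl)nona-2,6-dien-1-yl]-4-(triisopropylsilyloxy)phenol
Product: 14 Jaspaquinol
Conditions: TBAF, AcOH, THF, 0 °C, Ar
Reagents that add atoms: none
Why: Fluoride cleaves the aryl silyl ether (desilylation), acetic acid buffering and exclusion of air keep the hydroquinone from oxidation, and no acid strong enough to close a chroman onto C3′ is present.

## Compound list
1 | hydroquinone | Oc1ccc(O)cc1 | starting material
2 | acrylic acid | C=CC(=O)O | starting material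
3 | 6-hydroxychroman-2-one | O=C1CCc2cc(O)ccc2O1 | intermediate
4 | 6-(triisopropylsilyloxy)chroman-2-one | O=C1CCc2cc(O[Si](C(C)C)(C(C)C)C(C)C)ccc2O1 | intermediate
5 | 6-(triisopropylsilyloxy)-4H-chromen-2-yl diphenyl phosphate | O=P(Oc1ccccc1)(Oc1ccccc1)OC1=CCc2cc(O[Si](C(C)C)(C(C)C)C(C)C)ccc2O1 | intermediate
6 | dihydro-β-ionone | CC(=O)CCC1=C(C)CCCC1(C)C | starting material
7 | diethyl 4-(2,6,6-trimethylcyclohex-1-en-1-yl)but-1-en-2-yl phosphate | C=C(CCC1=C(C)CCCC1(C)C)OP(=O)(OCC)OCC | intermediate
8 | 2-(but-3-yn-1-yl)-1,3,3-trimethylcyclohex-1-ene | C#CCCC1=C(C)CCCC1(C)C | intermediate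
9 | dimethyl[(1E)-2-methyl-4-(2,6,6-trimethylcyclohex-1-en-1-yl)but-1-en-1-yl]alane | CC1=C(CC/C(C)=C/[Al](C)C)C(C)(C)CCC1 | intermediate
10 | 2-[(3E)-3-methylhexa-3,5-dien-1-yl]-1,3,3-trimethylcyclohex-1-ene | CC1=C(CC/C(C)=C/C=C)C(C)(C)CCC1 | intermediate
11 | 9-[(3E)-4-methyl-6-(2,6,6-trimethylcyclohex-1-en-1-yl)hex-3-en-1-yl]-9-borabicyclo[3.3.1]nonane | CC1=C(CC/C(C)=C/CCB2C3CCCC2CCC3)C(C)(C)CCC1 | intermediate
12 | 2-[(3E)-4-methyl-6-(2,6,6-trimethylcyclohex-1-en-1-yl)hex-3-en-1-yl]-6-(triisopropylsilyloxy)-4H-chromene | CC1=C(CC/C(C)=C/CCC2=CCc3cc(O[Si](C(C)C)(C(C)C)C(C)C)ccc3O2)C(C)(C)CCC1 | intermediate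
13 | 2-[(2E,6E)-3,7-dimethyl-9-(2,6,6-trimethylcyclohex-1-en-1-yl)nona-2,6-dien-1-yl]-4-(triisopropylsilyloxy)phenol | CC1=C(CC/C(C)=C/CC/C(C)=C/Cc2cc(O[Si](C(C)C)(C(C)C)C(C)C)ccc2O)C(C)(C)CCC1 | intermediate
14 | Jaspaquinol | CC1=C(CC/C(C)=C/CC/C(C)=C/Cc2cc(O)ccc2O)C(C)(C)CCC1 | target

## Count and risks
Total step count: 8. Longest linear sequence: 6 (steps 1, 2, 3, 6, 7, 8). The chain branch (steps 4, 5) joins at step 6.

**Step 7.** Nickel may insert too slowly into the alkenyl C–O bond, the enol-ether double bond may migrate before coupling, or the geometry may erode. The fallback sets out from 10 and comes back at 14.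
- The borane 11, made from 10 as in step 6, would be coupled (Suzuki–Miyaura) with (E)-3-iodobut-2-en-1-ol to the C20 (2E,6E)-allylic alcohol F1.
- Mesylation in the presence of LiCl would give the allylic chloride F2, and tributylstannyllithium would give the allylstannane F3.
- BF3·OEt2-promoted addition of F3 to 1,4-benzoquinone at −78 °C (carbonyl addition, [3,3] shift, aromatisation; KF work-up) would give 14 directly at the hydroquinone level.

**Step 3.** The aryl-lactone enolate may collapse to a ketene-phenoxide, C-phosphorylation may compete, or the ketene acetal phosphate may hydrolyse on handling or in the aqueous coupling of step 6. The fallback sets out from 4 and 10 and comes back at 12.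
- Lactone 4 would be opened with MeNH(OMe)·HCl/i-PrMgCl to the phenolic Weinreb amide F4.
- Borane 11, from 10, would be iodinated (I2, NaOMe) to the homoallylic iodide F5.
- Iodine–lithium exchange of F5 (t-BuLi) and addition to the magnesium phenoxide of F4 would give the keto-phenol F6.
- Azeotropic dehydration of the cyclic hemiketal of F6 (PPTS, PhH, reflux) under equilibrating conditions would close the endocyclic enol ether 12.

**Step 1.** Fries-type C-acylation may compete with conjugate C-alkylation, a second annulation may occur, or acrylic acid may oligomerise. The fallback sets out from 1 and comes back at 3. Pechmann condensation of 1 with malic acid in H2SO4 would give 6-hydroxycoumarin F7, and hydrogenation of its C3=C4 bond (H2, Pd/C, EtOAc) would give 3.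

## Further compounds
F1 | step 7 | (2E,6E)-3,7-dimethyl-9-(2,6,6-trimethylcyclohex-1-en-1-yl)nona-2,6-dien-1-ol | CC1=C(CC/C(C)=C/CC/C(C)=C/CO)C(C)(C)CCC1
F2 | step 7 | 2-[(3E,7E)-9-chloro-3,7-dimethylnona-3,7-dien-1-yl]-1,3,3-trimethylcyclohex-1-ene | CC1=C(CC/C(C)=C/CC/C(C)=C/CCl)C(C)(C)CCC1
F3 | step 7 | tributyl[(2E,6E)-3,7-dimethyl-9-(2,6,6-trimethylcyclohex-1-en-1-yl)nona-2,6-dien-1-yl]stannane | CC1=C(CC/C(C)=C/CC/C(C)=C/C[Sn](CCCC)(CCCC)CCCC)C(C)(C)CCC1
F4 | step 3 | 3-[2-hydroxy-5-(triisopropylsilyloxy)phenyl]-N-methoxy-N-methylpropanamide | CON(C)C(=O)CCc1cc(O[Si](C(C)C)(C(C)C)C(C)C)ccc1O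
F5 | step 3 | 2-[(3E)-6-iodo-3-methylhex-3-en-1-yl]-1,3,3-trimethylcyclohex-1-ene | CC1=C(CC/C(C)=C/CCI)C(C)(C)CCC1
F6 | step 3 | (6E)-1-[2-hydroxy-5-(triisopropylsilyloxy)phenyl]-7-methyl-9-(2,6,6-trimethylcyclohex-1-en-1-yl)non-6-en-3-one | CC1=C(CC/C(C)=C/CCC(=O)CCc2cc(O[Si](C(C)C)(C(C)C)C(C)C)ccc2O)C(C)(C)CCC1
F7 | step 1 | 6-hydroxycoumarin | O=c1ccc2cc(O)ccc2o1
A1 | direct plan | 2-geranyl-1,4-dimethoxybenzene | CC(C)=CCC/C(C)=C/Cc1cc(OC)ccc1OC
A2 | direct plan | (2E,6E)-8-(2,5-dimethoxyphenyl)-2,6-dimethylocta-2,6-dien-1-ol | OC/C(C)=C/CC/C(C)=C/Cc1cc(OC)ccc1OC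
A3 | direct plan | (2E,6E)-1-bromo-8-(2,5-dimethoxyphenyl)-2,6-dimethylocta-2,6-diene | BrC/C(C)=C/CC/C(C)=C/Cc1cc(OC)ccc1OC
A4 | direct plan | β-cyclogeranylmagnesium chloride | CC1=C(C[Mg]Cl)C(C)(C)CCC1
A5 | direct plan | Jaspaquinol dimethyl ether | CC1=C(CC/C(C)=C/CC/C(C)=C/Cc2cc(OC)ccc2OC)C(C)(C)CCC1
A6 | direct plan | 2-[(2E,6E)-3,7-dimethyl-9-(2,6,6-trimethylcyclohex-1-en-1-yl)nona-2,6-dien-1-yl]-1,4-benzoquinone | CC1=C(CC/C(C)=C/CC/C(C)=C/CC2=CC(=O)C=CC2=O)C(C)(C)CCC1
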